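**Plan**

- Retrosynthetic cuts, in order: the O–Si bond; the N1–O–CH3/C4=O pattern (back to a 3,4-dimethoxypyridine N-oxide by moving the methyl from O4 to the N-oxide oxygen); the two C–H bonds at C5/C6 (back to a C5=C6 alkene); C5–C1' of the octyl chain (back to the enol triflate of a C5 ketone); C8–C8a (back to a 1-(pyridin-3-yl)cyclobutanol); the pyridine–cyclobutane bond (back to a 5-bromopyridine and cyclobutanone).
- Forward: the pyridine ring is bought with C2, C3 and C4 already substituted; the carbocycle C5–C8 closes in one radical step; the octyl chain is then joined at C5; the N-methoxy-4-pyridone is unveiled last.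
- Enabling feature: the carbocycle C5–C8 is fused to the heterocycle at C4a/C8a, and C8a is the free carbon α to N1, where a nucleophilic alkyl radical adds to a protonated pyridine; C4, the other carbon ortho to C4a, is blocked by its methoxy group.
- Stereochemistry: the only stereocentre, C5 (R), comes from ligand-controlled iridium-catalysed hydrogenation of the C5=C6 alkene (step 7); no later step touches it.

Key step: step 4

Remarks on the chemistry: quinoline numbering is used for all bicyclic compounds (N1, C2 bearing CH2O, C3, C4, C4a, C5–C8, C8a). The target SMILES is read as the (5R) enantiomer. The sense of induction of the hydrogenation catalyst on this substrate cannot be predicted with certainty; the (S)-ligand is written and its antipode is to be used if a trial run shows the opposite sense.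

**Route**

Step 1
Reactants: 1 (3,4-dimethoxypyridin-2-yl)methanol
Product: 2 3,4-dimethoxy-2-(triisopropylsilyloxymethyl)pyridine
Conditions: TIPSCl, imidazole, DMF, 25 °C
Reagents that add atoms: chlorotriisopropylsilane, CC(C)[Si](Cl)(C(C)C)C(C)C
Why: Silyl ether formation on a primary alcohol is reliable, and the bulky triisopropylsilyl group should withstand the organolithium, acidic radical, amide base and Grignard conditions that follow.

Step 2
Reactants: 2 3,4-dimethoxy-2-(triisopropylsilyloxymethyl)pyridine
Product: 3 5-bromo-3,4-dimethoxy-2-(triisopropylsilyloxymethyl)pyridine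
Conditions: NBS (1.05 equiv), MeCN, 25→50 °C, dark
Reagents that add atoms: N-bromosuccinimide, O=C1CCC(=O)N1Br
Why: Electrophilic aromatic bromination should occur at C5 of the pyridine, the free position ortho to the 4-methoxy group and β to nitrogen, because its σ-complex is stabilised by that oxygen without placing positive charge on nitrogen, which attack at C6 would do.

Step 3
Reactants: 3 5-bromo-3,4-dimethoxy-2-(triisopropylsilyloxymethyl)pyridine; 4 cyclobutanone
Product: 6 1-[4,5-dimethoxy-6-(triisopropylsilyloxymethyl)pyridin-3-yl]cyclobutan-1-ol, via aryllithium 5 (not isolated)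
Conditions: n-BuLi (1.05 equiv), THF, −78 °C; then 4, −78→0 °C; H2O
Reagents that add atoms: cyclobutanone 4, O=C1CCC1
Why: Bromine–lithium exchange at −78 °C is faster than deprotonation of the picolylic CH2 or addition to the ring, and the aryllithium should undergo 1,2-addition to the strained, strongly electrophilic cyclobutanone.

Step 4
Reactants: 6 1-[4,5-dimethoxy-6-(triisopropylsilyloxymethyl)pyridin-3-yl]cyclobutan-1-ol
Product: 7 3,4-dimethoxy-2-(triisopropylsilyloxymethyl)-7,8-dihydroquinolin-5(6H)-one
Conditions: AgNO3 (0.2 equiv), K2S2O8 (2.5 equiv), CF3CO2H (1.5 equiv), MeCN/H2O 1:1, 50 °C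
Reagents that add atoms: none
Why: Persulfate oxidises monovalent silver to divalent silver, which converts the tertiary cyclobutanol into an alkoxy radical, and β-scission relieves the four-ring strain to leave a primary alkyl radical at the future C8, tethered through the new C5 ketone to C4a. This nucleophilic radical should add to C8a of the pyridine protonated by trifluoroacetic acid, forming the C8–C8a bond, and the adduct is rearomatised by oxidation and loss of a proton. The closest known reaction type is the silver/persulfate oxidative ring expansion of 1-arylcyclobutanols to 1-tetralones, here terminated by an intramolecular Minisci alkylation. The six-membered ring C4a–C5–C6–C7–C8–C8a closes in a 6-endo sense with respect to the C4a=C8a bond (6-exo if counted on the C8a=N1 iminium bond), and no stereocentre is formed. The step needs attack at C8a and not at C4 or ipso at C4a. C8a is the only unsubstituted carbon α to the protonated nitrogen, C4 carries a methoxy group and offers no hydrogen for rearomatisation, and spiro closure at C4a would give a five-membered adduct that cannot aromatise, so polarity matching and tether length should secure the regiochemistry.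

Step 5
Reactants: 7 3,4-dimethoxy-2-(triisopropylsilyloxymethyl)-7,8-dihydroquinolin-5(6H)-one
Product: 9 3,4-dimethoxy-2-(triisopropylsilyloxymethyl)-7,8-dihydroquinolin-5-yl trifluoromethanesulfonate, via potassium enolate 8 (not isolated)
Conditions: KN(SiMe3)2, THF, −78 °C; then PhNTf2, −78→0 °C
Reagents that add atoms: N-phenylbis(trifluoromethanesulfonimide), O=S(=O)(N(c1ccccc1)S(=O)(=O)C(F)(F)F)C(F)(F)F
Why: Kinetic deprotonation of the aryl ketone at C6 and O-sulfonylation of the enolate (enol triflate formation) fixes the future double bond between C5 and C6.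

Step 6
Reactants: 9 3,4-dimethoxy-2-(triisopropylsilyloxymethyl)-7,8-dihydroquinolin-5-yl trifluoromethanesulfonate; 10 octylmagnesium bromide
Product: 11 3,4-dimethoxy-5-octyl-2-(triisopropylsilyloxymethyl)-7,8-dihydroquinoline
Conditions: Fe(acac)3 (5 mol%), THF/NMP, −30→0 °C
Reagents that add atoms: octylmagnesium bromide 10, CCCCCCCC[Mg]Br
Why: Iron-catalysed Kumada-type cross-coupling of alkenyl triflates with primary alkyl Grignard reagents is fast at low temperature, tolerates the silyl ether and the pyridine, and should place the octyl chain at C5 with the alkene position defined.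

Step 7
Reactants: 11 3,4-dimethoxy-5-octyl-2-(triisopropylsilyloxymethyl)-7,8-dihydroquinoline
Product: 12 (5R)-3,4-dimethoxy-5-octyl-2-(triisopropylsilyloxymethyl)-5,6,7,8-tetrahydroquinoline
Conditions: H2 (50 bar), [Ir(cod)((S)-L1)][B(3,5-(CF3)2C6H3)4] (2 mol%), CH2Cl2, 25 °C; L1 = 8-(di-tert-butylphosphinooxy)-2-phenyl-5,6,7,8-tetrahydroquinoline
Reagents that add atoms: none
Why: Iridium N,P-ligand-catalysed asymmetric hydrogenation of unfunctionalised trisubstituted alkenes of the 1-alkyl-3,4-dihydronaphthalene type is established; the chiral ligand differentiates the two faces of the C5=C6 bond and sets C5 as R, while the ring nitrogen, flanked by two substituents, should bind the catalyst only weakly.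

Step 8
Reactants: 12 (5R)-3,4-dimethoxy-5-octyl-2-(triisopropylsilyloxymethyl)-5,6,7,8-tetrahydroquinoline
Product: 13 (5R)-3,4-dimethoxy-5-octyl-2-(triisopropylsilyloxymethyl)-5,6,7,8-tetrahydroquinoline 1-oxide
Conditions: mCPBA (1.2 equiv), CH2Cl2, 0→25 °C
Reagents that add atoms: 3-chloroperoxybenzoic acid, OOC(=O)c1cccc(Cl)c1
Why: Peracid N-oxidation of electron-rich 2,6-dialkylpyridines is routine and should leave the silyl ether and the C5 stereocentre untouched.

Step 9
Reactants: 13 (5R)-3,4-dimethoxy-5-octyl-2-(triisopropylsilyloxymethyl)-5,6,7,8-tetrahydroquinoline 1-oxide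
Product: 15 (5R)-1,3-dimethoxy-5-octyl-2-(triisopropylsilyloxymethyl)-5,6,7,8-tetrahydroquinolin-4(1H)-one, via N-methoxyquinolinium iodide 14 (not isolated)
Conditions: MeI (10 equiv), MeCN, 70 °C, sealed vessel, dark
Reagents that add atoms: iodomethane, CI
Why: O-Methylation of the N-oxide gives an N-methoxypyridinium ion in which only the 4-methoxy group is a vinylogous O-methyl imidate, so iodide should remove that methyl by SN2 and release the neutral N-methoxy-4-pyridone; this is the alkyl-transfer isomerisation of alkoxypyridine N-oxides to N-alkoxypyridones (a Hilbert–Johnson-type transalkylation), and demethylation at N–O is reversible and unproductive.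

Step 10
Reactants: 15 (5R)-1,3-dimethoxy-5-octyl-2-(triisopropylsilyloxymethyl)-5,6,7,8-tetrahydroquinolin-4(1H)-one
Product: 16 (5R)-2-(hydroxymethyl)-1,3-dimethoxy-5-octyl-5,6,7,8-tetrahydroquinolin-4(1H)-one
Conditions: Bu4NF, AcOH, THF, 0→25 °C
Reagents that add atoms: none
Why: Fluoride-mediated desilylation, buffered with acetic acid, should free the primary alcohol without affecting the N-methoxypyridone or the C5 stereocentre.

**Compound list**

1 | (3,4-dimethoxypyridin-2-yl)methanol | COc1ccnc(CO)c1OC | starting material
2 | 3,4-dimethoxy-2-(triisopropylsilyloxymethyl)pyridine | COc1ccnc(CO[Si](C(C)C)(C(C)C)C(C)C)c1OC | intermediate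
3 | 5-bromo-3,4-dimethoxy-2-(triisopropylsilyloxymethyl)pyridine | COc1c(Br)cnc(CO[Si](C(C)C)(C(C)C)C(C)C)c1OC | intermediate
4 | cyclobutanone | O=C1CCC1 | starting material
5 | [4,5-dimethoxy-6-(triisopropylsilyloxymethyl)pyridin-3-yl]lithium | COc1c([Li])cnc(CO[Si](C(C)C)(C(C)C)C(C)C)c1OC | intermediate
6 | 1-[4,5-dimethoxy-6-(triisopropylsilyloxymethyl)pyridin-3-yl]cyclobutan-1-ol | COc1c(C2(O)CCC2)cnc(CO[Si](C(C)C)(C(C)C)C(C)C)c1OC | intermediate
7 | 3,4-dimethoxy-2-(triisopropylsilyloxymethyl)-7,8-dihydroquinolin-5(6H)-one | COc1c(CO[Si](C(C)C)(C(C)C)C(C)C)nc2c(c1OC)C(=O)CCC2 | intermediate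
8 | potassium 3,4-dimethoxy-2-(triisopropylsilyloxymethyl)-7,8-dihydroquinolin-5-olate | COc1c(CO[Si](C(C)C)(C(C)C)C(C)C)nc2c(c1OC)C([O-])=CCC2.[K+] | intermediate
9 | 3,4-dimethoxy-2-(triisopropylsilyloxymethyl)-7,8-dihydroquinolin-5-yl trifluoromethanesulfonate | COc1c(CO[Si](C(C)C)(C(C)C)C(C)C)nc2c(c1OC)C(OS(=O)(=O)C(F)(F)F)=CCC2 | intermediate
10 | octylmagnesium bromide | CCCCCCCC[Mg]Br | starting material
11 | 3,4-dimethoxy-5-octyl-2-(triisopropylsilyloxymethyl)-7,8-dihydroquinoline | CCCCCCCCC1=CCCc2nc(CO[Si](C(C)C)(C(C)C)C(C)C)c(OC)c(OC)c12 | intermediate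
12 | (5R)-3,4-dimethoxy-5-octyl-2-(triisopropylsilyloxymethyl)-5,6,7,8-tetrahydroquinoline | CCCCCCCC[C@@H]1CCCc2nc(CO[Si](C(C)C)(C(C)C)C(C)C)c(OC)c(OC)c12 | intermediate
13 | (5R)-3,4-dimethoxy-5-octyl-2-(triisopropylsilyloxymethyl)-5,6,7,8-tetrahydroquinoline 1-oxide | CCCCCCCC[C@@H]1CCCc2c1c(OC)c(OC)c(CO[Si](C(C)C)(C(C)C)C(C)C)[n+]2[O-] | intermediate
14 | (5R)-1,3,4-trimethoxy-5-octyl-2-(triisopropylsilyloxymethyl)-5,6,7,8-tetrahydroquinolin-1-ium iodide | CCCCCCCC[C@@H]1CCCc2c1c(OC)c(OC)c(CO[Si](C(C)C)(C(C)C)C(C)C)[n+]2OC.[I-] | intermediate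
15 | (5R)-1,3-dimethoxy-5-octyl-2-(triisopropylsilyloxymethyl)-5,6,7,8-tetrahydroquinolin-4(1H)-one | CCCCCCCC[C@@H]1CCCc2c1c(=O)c(OC)c(CO[Si](C(C)C)(C(C)C)C(C)C)n2OC | intermediate
16 | (5R)-2-(hydroxymethyl)-1,3-dimethoxy-5-octyl-5,6,7,8-tetrahydroquinolin-4(1H)-one | CCCCCCCC[C@@H]1CCCc2c1c(=O)c(OC)c(CO)n2OC | target

**Step count**

Total: 10 steps. Longest linear sequence: 10 steps (from 1).

**Steps most likely to fail, with fallbacks**

Step 4. The tethered radical may be reduced or oxidised before it forms the C–C bond, or may close at the methoxy-bearing C4 instead of C8a. The fallback sets out from bromide 3 and makes the C8–C8a bond intermolecularly, where only one α/γ position is open. Decarboxylative Minisci alkylation of 3 with 5-methoxy-5-oxopentanoic acid (AgNO3, K2S2O8, CF3CO2H, MeCN/H2O) should give methyl 4-[3-bromo-4,5-dimethoxy-6-(triisopropylsilyloxymethyl)pyridin-2-yl]butanoate F1. Bromine–lithium exchange (n-BuLi, THF, −100 °C) followed by Parham cycloacylation on the ester then closes the C4a–C5 bond, and the route is rejoined at ketone 7.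

Step 7. Facial discrimination may be poor on an alkene crowded by the peri 4-methoxy group, or the ring nitrogen may inhibit the catalyst. The fallback sets out from alkene 11 and replaces asymmetric catalysis by resolution. Hydrogenation over Pd/C (H2, EtOAc) should give racemic 3,4-dimethoxy-5-octyl-2-(triisopropylsilyloxymethyl)-5,6,7,8-tetrahydroquinoline F2. Preparative supercritical-fluid chromatography on a chiral stationary phase then removes (5S)-3,4-dimethoxy-5-octyl-2-(triisopropylsilyloxymethyl)-5,6,7,8-tetrahydroquinoline F3, and the route is rejoined at 12.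

Step 9. Methyl transfer from O4 may stall at the pyridinium salt, or the N-methoxypyridinium ion may decompose by N–O cleavage. The fallback sets out from N-oxide 13 and builds the N–O–CH3 bond by alkylation of an N-hydroxypyridone. Heating 13 in 6 M HCl/1,4-dioxane (80 °C) should cleave the activated 4-methyl ether of the N-protonated oxide together with the silyl ether, giving (5R)-1-hydroxy-2-(hydroxymethyl)-3-methoxy-5-octyl-5,6,7,8-tetrahydroquinolin-4(1H)-one F4. Methylation of its N-hydroxy group, by far the most acidic site, with MeI and K2CO3 in DMF at 25 °C rejoins the route at the target 16.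

**Further compounds**

F1 | step 4 | methyl 4-[3-bromo-4,5-dimethoxy-6-(triisopropylsilyloxymethyl)pyridin-2-yl]butanoate | COC(=O)CCCc1nc(CO[Si](C(C)C)(C(C)C)C(C)C)c(OC)c(OC)c1Br
F2 | step 7 | racemic 3,4-dimethoxy-5-octyl-2-(triisopropylsilyloxymethyl)-5,6,7,8-tetrahydroquinoline | CCCCCCCCC1CCCc2nc(CO[Si](C(C)C)(C(C)C)C(C)C)c(OC)c(OC)c12
F3 | step 7 | (5S)-3,4-dimethoxy-5-octyl-2-(triisopropylsilyloxymethyl)-5,6,7,8-tetrahydroquinoline | CCCCCCCC[C@H]1CCCc2nc(CO[Si](C(C)C)(C(C)C)C(C)C)c(OC)c(OC)c12
F4 | step 9 | (5R)-1-hydroxy-2-(hydroxymethyl)-3-methoxy-5-octyl-5,6,7,8-tetrahydroquinolin-4(1H)-one | CCCCCCCC[C@@H]1CCCc2c1c(=O)c(OC)c(CO)n2O
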